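**Retrosynthetic overview**

1. Labels: C1 is the quaternary carbon with CH3 and CH2OAng; C2, C3, C8 and C7 form the cyclobutane (C2 on C1, C8 methylated); C4(CH3)–C5–C6(=O) spans C3 to C7; C9–C10(OAng)–C11(OAng) runs from C8 back to C1. The strategy rests on the cyclobutane and the ring C2–C3–C4–C5–C6–C7 sharing C2, C3 and C7 as a bicyclo[3.1.1]heptane, the formal [2+2] adduct of a ketene C7=C2=O and an E-alkene C3=C8 tethered through C4–C5–C6, with C6 arriving as a methylene.
2. Target ⇒ three angelates put on one per step in order of accessibility (primary oxygen, then C10 after desilylation, then C11) ⇒ C6 methylene (ozonolysis) ⇒ opening of C1–C11 (intramolecular Mukaiyama aldol, seven-membered ring) ⇒ removal of C1 from C2 (olefination of the C2 cyclobutanone, conjugate reduction from the bridge face).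
3. Cyclobutanone ⇒ vinylketene from a (2E,6E)-3-methyl-2,6-dienoyl chloride; C2–C3 and C7–C8 form in one step and C4 relays its configuration to C3, C7 and C8.
4. Acid chloride ⇒ methyl ketone (Horner–Wadsworth–Emmons) ⇒ E-alkenylboronate plus (E)-pent-3-en-2-one (rhodium–BINAP conjugate addition sets C4) ⇒ alkyne (carboalumination) ⇒ (S)-benzyl glycidyl ether (C10).
5. Ring order: cyclobutane and six-membered ring together, seven-membered ring last.

Key step: step 8

Remark: C-labels are those of the overview. Alkene-isomer and C1-epimer mixtures formed in steps 9–12 converge by step 15 and are carried on. (S)-BINAP is assumed to give the 4R ketone by analogy with BINAP–rhodium additions to acyclic E-enones, the antipodal ligand being used otherwise. In 22–30 the C10 oxygen and the C11 oxygen are trans, the C11 oxygen and the oxygenated carbon on C1 are trans, and the C1 methyl lies on the C3 side; the SMILES in the compound list give every ring stereocentre.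

**Route**

Step 1
Reactants: 1 (S)-benzyl glycidyl ether
Product: 2 (2S)-1-(benzyloxy)pent-4-yn-2-ol
Conditions: HC≡CLi·H2NCH2CH2NH2, DMSO, 0 °C to rt; aq NH4Cl
Reagents that add atoms: lithium acetylide–ethylenediamine complex, [Li+].[C-]#C.NCCN
Why: Epoxide alkynylation, in which the acetylide opens the oxirane by SN2 attack at the unsubstituted carbon, so the C10 stereocentre of 1 is carried over unchanged and C9, C8 and C3 are in place.

Step 2
Reactants: 2 (2S)-1-(benzyloxy)pent-4-yn-2-ol
Product: 3 {[(2S)-1-(benzyloxy)pent-4-yn-2-yl]oxy}tri(propan-2-yl)silane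
Conditions: TIPSOTf, 2,6-lutidine, CH2Cl2, 0 °C
Reagents that add atoms: triisopropylsilyl trifluoromethanesulfonate, CC(C)[Si](OS(=O)(=O)C(F)(F)F)(C(C)C)C(C)C
Why: Silylation of the secondary alcohol with a silyl triflate and a hindered pyridine base; the triisopropylsilyl ether is chosen because it is stable to the base, hydride, electron-transfer and Lewis-acid steps ahead, resists 1,2-silyl migration and does not chelate in step 15.

Step 3
Reactants: 3 {[(2S)-1-(benzyloxy)pent-4-yn-2-yl]oxy}tri(propan-2-yl)silane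
Product: 5 2-[(1E,4S)-5-(benzyloxy)-2-methyl-4-{[tri(propan-2-yl)silyl]oxy}pent-1-en-1-yl]-4,4,5,5-tetramethyl-1,3,2-dioxaborolane, via alkenyldimethylalane 4 (not isolated)
Conditions: AlMe3, Cp2ZrCl2 (25 mol%), CH2Cl2, 0 °C to rt; then i-PrOBpin, 0 °C to rt; aqueous work-up
Reagents that add atoms: trimethylaluminium, C[Al](C)C; 2-isopropoxy-4,4,5,5-tetramethyl-1,3,2-dioxaborolane, CC(C)OB1OC(C)(C)C(C)(C)O1
Why: Negishi carboalumination (zirconium-catalysed syn addition of CH3–Al across the terminal alkyne, methyl to the internal carbon) fixes the E geometry of the future C3=C8 bond, and the alkenyl group is then passed from aluminium to boron by the alkoxyboronate with retention.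

Step 4
Reactants: 5 alkenylboronate from step 3; 6 (E)-pent-3-en-2-one
Product: 7 (4R,5E,8S)-9-(benzyloxy)-4,6-dimethyl-8-{[tri(propan-2-yl)silyl]oxy}non-5-en-2-one
Conditions: [RhCl(C2H4)2]2 (2.5 mol%), (S)-BINAP (5.5 mol%), KOH (20 mol%), 1,4-dioxane–H2O 10:1, 50 °C
Reagents that add atoms: none
Why: Hayashi–Miyaura addition, in which transmetalation gives an alkenyl–rhodium–BINAP species that inserts the enone on the face selected by the ligand, so C4 is set (R) by catalyst control with retention of the E alkene geometry and without influence from the remote C10 centre.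

Step 5
Reactants: 7 methyl ketone from step 4; 8 triethyl phosphonoacetate
Product: 9 ethyl (2E,5R,6E,9S)-10-(benzyloxy)-3,5,7-trimethyl-9-{[tri(propan-2-yl)silyl]oxy}deca-2,6-dienoate
Conditions: NaH, THF, 0 °C to reflux; chromatography
Reagents that add atoms: none
Why: Horner–Wadsworth–Emmons olefination of the methyl ketone should favour the E enoate, which places the ester cis to the methyl on C6 that is deprotonated in step 8; the minor Z isomer is removed by chromatography.

Step 6
Reactants: 9 dienoate from step 5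
Product: 10 (2E,5R,6E,9S)-10-(benzyloxy)-3,5,7-trimethyl-9-{[tri(propan-2-yl)silyl]oxy}deca-2,6-dienoic acid
Conditions: LiOH·H2O, THF–MeOH–H2O, 50 °C; then 1 M HCl to pH 3, 0 °C
Reagents that add atoms: lithium hydroxide, [Li+].[OH-]
Why: Saponification of the conjugated ester by hydroxide leaves the silyl ether, the benzyl ether and both alkene geometries untouched.

Step 7
Reactants: 10 dienoic acid from step 6
Product: 11 (2E,5R,6E,9S)-10-(benzyloxy)-3,5,7-trimethyl-9-{[tri(propan-2-yl)silyl]oxy}deca-2,6-dienoyl chloride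
Conditions: 1-chloro-N,N,2-trimethylprop-1-en-1-amine, CH2Cl2, 0 °C to rt; solvent changed to toluene
Reagents that add atoms: 1-chloro-N,N,2-trimethylprop-1-en-1-amine, CC(C)=C(Cl)N(C)C
Why: Acid chloride formation with the Ghosez α-chloroenamine proceeds under neutral conditions without free HCl, so the silyl ether and both trisubstituted alkenes are preserved and the crude chloride can be used at once.

Step 8
Reactants: 11 dienoyl chloride from step 7
Product: 13 7-[(2S)-3-(benzyloxy)-2-{[tri(propan-2-yl)silyl]oxy}propyl]-4,7-dimethyl-2-methylidenebicyclo[3.1.1]heptan-6-one (skeleton labels: C2 ketone, C6 methylene, C8 methyl syn to the C4–C5–C6 bridge, C4 methyl on the C2 side), via vinylketene 12 (not isolated)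
Conditions: Et3N (3 equiv), toluene, reflux; 11 added over 4 h (final 0.01 M)
Reagents that add atoms: none
Why: The amine removes HCl from 11 by deprotonating the methyl on C6 that lies cis to the acyl group, which gives vinylketene 12 with the C6 methylene already in place. The electrophilic ketene carbon C2 then bonds to the less substituted alkene carbon C3 while positive charge develops at the tertiary C8 and is captured by C7; this is an asynchronous thermal ketene–alkene [2+2], suprafacial on the alkene, and its closest known type is the intramolecular cycloaddition of vinylketenes from 3-methyl-2,6-dienoyl chlorides to 2-methylenebicyclo[3.1.1]heptan-6-ones. The six-membered ring closes 6-exo through C2–C3 across the C4–C5–C6 tether and the cyclobutane closes through C7–C8. At C8 the E geometry (C4 cis to the C8 methyl) is retained, so the methyl ends syn to the three-carbon bridge and C9 anti; C3 and C7 are fixed by the bridged junction, and their sense relative to C4 is set by allylic 1,3-strain, which keeps the C4 hydrogen eclipsed toward the C8 methyl so that the ketene arrives on the alkene face carrying C5 and the C4 methyl ends on the C2 side. The step needs bridged rather than fused regiochemistry, secured by the trisubstituted alkene with its more substituted carbon distal to the tether; deprotonation at the methyl and not at C5, secured by the E enoyl chloride; and suppression of ketene dimerisation, secured by slow addition at high dilution.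

Step 9
Reactants: 13 cyclobutanone from step 8; 14 diethyl (1-cyanoethyl)phosphonate
Product: 15 2-[7-{(2S)-3-(benzyloxy)-2-{[tri(propan-2-yl)silyl]oxy}propyl}-4,7-dimethyl-2-methylidenebicyclo[3.1.1]heptan-6-ylidene]propanenitrile (both C2=C1 isomers)
Conditions: NaH, THF, 0 °C to reflux
Reagents that add atoms: none
Why: Horner–Wadsworth–Emmons olefination with the small cyano-stabilised phosphonate anion suits the strained, non-enolisable cyclobutanone (both α-carbons are bridgeheads), attack on C2 coming from the bridge face because the other face is blocked by the axial C9 methylene on C8; the alkene geometry is of no consequence.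

Step 10
Reactants: 15 alkylidene nitrile from step 9
Product: 16 2-[7-{(2S)-3-(benzyloxy)-2-{[tri(propan-2-yl)silyl]oxy}propyl}-4,7-dimethyl-2-methylidenebicyclo[3.1.1]heptan-6-yl]propanenitrile (C2–H syn to the C4–C5–C6 bridge; both C1 epimers)
Conditions: Mg turnings, MeOH, 0 °C to rt
Reagents that add atoms: none
Why: Dissolving-metal conjugate reduction with magnesium in methanol touches only the conjugated nitrile, and protonation of C2 from the bridge face, the opposite face being screened by the C9 methylene on C8, should place hydrogen syn to the C4–C5–C6 bridge and C1 anti to it, cis to C9.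

Step 11
Reactants: 16 nitrile from step 10
Product: 18 2-[7-{(2S)-3-(benzyloxy)-2-{[tri(propan-2-yl)silyl]oxy}propyl}-4,7-dimethyl-2-methylidenebicyclo[3.1.1]heptan-6-yl]propanal (both C1 epimers), via diisobutylaluminium aldimine 17 (not isolated)
Conditions: i-Bu2AlH, toluene, −78 °C; aqueous sodium potassium tartrate, pH 7 buffer, rt
Reagents that add atoms: water, O
Why: Partial reduction of the nitrile, in which one hydride adds to give an aluminated aldimine that is stable in the cold and is hydrolysed to the aldehyde on buffered work-up while the ethers and the methylene are inert.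

Step 12
Reactants: 18 aldehyde from step 11
Product: 19 tert-butyl({2-[7-{(2S)-3-(benzyloxy)-2-{[tri(propan-2-yl)silyl]oxy}propyl}-4,7-dimethyl-2-methylidenebicyclo[3.1.1]heptan-6-yl]prop-1-en-1-yl}oxy)dimethylsilane (both enol ether isomers)
Conditions: TBSOTf, Et3N, CH2Cl2, 0 °C to rt
Reagents that add atoms: tert-butyldimethylsilyl trifluoromethanesulfonate, CC(C)(C)[Si](C)(C)OS(=O)(=O)C(F)(F)F
Why: Soft enolisation of the α-branched aldehyde with a silyl triflate and an amine gives the only possible enol silane (one α-hydrogen), which erases the C1 epimer mixture and stores the C1 nucleophile for step 15.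

Step 13
Reactants: 19 enol silane from step 12
Product: 20 (2S)-3-[6-{1-[(tert-butyldimethylsilyl)oxy]prop-1-en-2-yl}-4,7-dimethyl-2-methylidenebicyclo[3.1.1]heptan-7-yl]-2-{[tri(propan-2-yl)silyl]oxy}propan-1-ol
Conditions: lithium 4,4′-di-tert-butylbiphenylide (LiDBB), THF, −78 °C; aq NH4Cl at −78 °C
Reagents that add atoms: none
Why: Reductive debenzylation by electron transfer from the arene radical anion frees the C11 alcohol at low temperature while the silyl ether, the electron-rich enol silane and the isolated alkene are not reduced.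

Step 14
Reactants: 20 primary alcohol from step 13
Product: 21 (2S)-3-[6-{1-[(tert-butyldimethylsilyl)oxy]prop-1-en-2-yl}-4,7-dimethyl-2-methylidenebicyclo[3.1.1]heptan-7-yl]-2-{[tri(propan-2-yl)silyl]oxy}propanal
Conditions: SO3·pyridine, DMSO, i-Pr2NEt, CH2Cl2, 0 °C; used crude
Reagents that add atoms: none
Why: Parikh–Doering oxidation converts the primary alcohol into the α-silyloxy aldehyde under mildly basic conditions that neither hydrolyse the enol silane nor epimerise C10.

Step 15
Reactants: 21 enol silane aldehyde from step 14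
Product: 22 5-hydroxy-2,6,11-trimethyl-9-methylidene-4-{[tri(propan-2-yl)silyl]oxy}tricyclo[5.4.0.0²,⁸]undecane-6-carbaldehyde (skeleton labels: C1 bears CH3 and CHO, C11 OH, C10 OSi; configuration as in the target)
Conditions: BF3·OEt2 (1.1 equiv), CH2Cl2, −78 °C, 0.005 M; aq NaHCO3
Reagents that add atoms: none
Why: Intramolecular Mukaiyama aldol, in which the enol silane on C2 and the aldehyde arm on C8 are both axial on the cyclobutane face away from the three-carbon bridge and so hold C1 and C11 within bonding distance, and closure through an open transition state with the BF3-bound aldehyde oxygen turned away from both the C10 silyloxy group (polar, non-chelated arrangement) and the oxygen-bearing enol carbon should place the C11 hydroxyl trans to C10–O and trans to the new formyl group on C1, the all-trans pattern of the target.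

Step 16
Reactants: 22 aldol from step 15
Product: 23 6-(hydroxymethyl)-2,6,11-trimethyl-9-methylidene-4-{[tri(propan-2-yl)silyl]oxy}tricyclo[5.4.0.0²,⁸]undecan-5-ol
Conditions: NaBH4, MeOH, 0 °C
Reagents that add atoms: none
Why: Borohydride reduction of the neopentyl aldehyde to the primary alcohol is fast enough to forestall retro-aldol cleavage and leaves the methylene and the silyl ether alone.

Step 17
Reactants: 23 diol from step 16
Product: 25 5-hydroxy-6-(hydroxymethyl)-2,6,11-trimethyl-4-{[tri(propan-2-yl)silyl]oxy}tricyclo[5.4.0.0²,⁸]undecan-9-one, via spiro-ozonide 24 (not isolated)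
Conditions: O3, CH2Cl2, −78 °C; then Me2S, −78 °C to rt
Reagents that add atoms: ozone, [O-][O+]=O
Why: Ozonolysis with reductive work-up cleaves the only alkene present, the C6 methylene, to the C6 ketone before any angelate is in the molecule, and the adjacent bridgehead C7 cannot enolise so no stereocentre is at risk.

Step 18
Reactants: 25 hydroxy ketone from step 17; 26 angelic acid
Product: 27 [5-hydroxy-2,6,11-trimethyl-9-oxo-4-{[tri(propan-2-yl)silyl]oxy}tricyclo[5.4.0.0²,⁸]undecan-6-yl]methyl (2Z)-2-methylbut-2-enoate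
Conditions: 26 (1.1 equiv), 2,4,6-trichlorobenzoyl chloride, Et3N, toluene, rt; then 25, 50 °C
Reagents that add atoms: none
Why: Yamaguchi-type esterification through the mixed anhydride of angelic acid, run without a nucleophilic catalyst so that the Z geometry of the acyl group is kept, should take only the primary hydroxyl because the C11 hydroxyl is shielded by the quaternary C1 on one side and the silyloxy-bearing C10 on the other.

Step 19
Reactants: 27 mono-angelate from step 18
Product: 28 (4,5-dihydroxy-2,6,11-trimethyl-9-oxotricyclo[5.4.0.0²,⁸]undecan-6-yl)methyl (2Z)-2-methylbut-2-enoate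
Conditions: HF·pyridine, THF–pyridine, 0 °C to rt
Reagents that add atoms: none
Why: Fluoride-mediated desilylation under buffered, weakly acidic conditions frees the C10 alcohol without cleaving or moving the angelate, and it is placed after ozonolysis because the acid-sensitive methylene next to the cyclobutane is by then gone.

Step 20
Reactants: 28 diol from step 19; 26 angelic acid
Product: 29 {5-hydroxy-2,6,11-trimethyl-4-[(2Z)-2-methylbut-2-enoyloxy]-9-oxotricyclo[5.4.0.0²,⁸]undecan-6-yl}methyl (2Z)-2-methylbut-2-enoate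
Conditions: 26 (1.2 equiv), 2,4,6-trichlorobenzoyl chloride, Et3N, toluene, rt; then 28, 80 °C
Reagents that add atoms: none
Why: The same mixed-anhydride esterification should acylate the C10 hydroxyl, which has a methylene neighbour, ahead of the C11 hydroxyl next to the quaternary C1, and any C11 ester or triester formed alongside is carried on because it converges in step 21.

Step 21
Reactants: 29 bis-angelate from step 20; 26 angelic acid
Product: 30 {2,6,11-trimethyl-4,5-bis[(2Z)-2-methylbut-2-enoyloxy]-9-oxotricyclo[5.4.0.0²,⁸]undecan-6-yl}methyl (2Z)-2-methylbut-2-enoate (CNP0214984.1)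
Conditions: 26 (3 equiv), 2,4,6-trichlorobenzoyl chloride, Et3N, toluene, rt; then 29, 80–100 °C
Reagents that add atoms: none
Why: Esterification of the last, neopentyl-type secondary hydroxyl uses an excess of the mixed anhydride in hot toluene, the Yamaguchi-type protocol under which hindered alcohols should give angelates and not tiglates because no nucleophilic catalyst adds reversibly to the activated enoyl group.

**Compound list**

1 | (S)-benzyl glycidyl ether | C1[C@H](O1)COCc2ccccc2 | starting material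
2 | (2S)-1-(benzyloxy)pent-4-yn-2-ol | C#CC[C@H](O)COCc1ccccc1 | intermediate
3 | {[(2S)-1-(benzyloxy)pent-4-yn-2-yl]oxy}tri(propan-2-yl)silane | C#CC[C@H](O[Si](C(C)C)(C(C)C)C(C)C)COCc1ccccc1 | intermediate
4 | [(1E,4S)-5-(benzyloxy)-2-methyl-4-{[tri(propan-2-yl)silyl]oxy}pent-1-en-1-yl]dimethylalumane | C[Al](C)/C=C(\C)C[C@H](O[Si](C(C)C)(C(C)C)C(C)C)COCc1ccccc1 | intermediate
5 | 2-[(1E,4S)-5-(benzyloxy)-2-methyl-4-{[tri(propan-2-yl)silyl]oxy}pent-1-en-1-yl]-4,4,5,5-tetramethyl-1,3,2-dioxaborolane | CC1(C)OB(OC1(C)C)/C=C(\C)C[C@H](O[Si](C(C)C)(C(C)C)C(C)C)COCc2ccccc2 | intermediate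
6 | (E)-pent-3-en-2-one | C/C=C/C(C)=O | starting material
7 | (4R,5E,8S)-9-(benzyloxy)-4,6-dimethyl-8-{[tri(propan-2-yl)silyl]oxy}non-5-en-2-one | CC(=O)C[C@@H](C)/C=C(\C)C[C@H](O[Si](C(C)C)(C(C)C)C(C)C)COCc1ccccc1 | intermediate
8 | triethyl phosphonoacetate | CCOC(=O)CP(=O)(OCC)OCC | starting material
9 | ethyl (2E,5R,6E,9S)-10-(benzyloxy)-3,5,7-trimethyl-9-{[tri(propan-2-yl)silyl]oxy}deca-2,6-dienoate | CCOC(=O)/C=C(\C)C[C@@H](C)/C=C(\C)C[C@H](O[Si](C(C)C)(C(C)C)C(C)C)COCc1ccccc1 | intermediate
10 | (2E,5R,6E,9S)-10-(benzyloxy)-3,5,7-trimethyl-9-{[tri(propan-2-yl)silyl]oxy}deca-2,6-dienoic acid | OC(=O)/C=C(\C)C[C@@H](C)/C=C(\C)C[C@H](O[Si](C(C)C)(C(C)C)C(C)C)COCc1ccccc1 | intermediate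
11 | (2E,5R,6E,9S)-10-(benzyloxy)-3,5,7-trimethyl-9-{[tri(propan-2-yl)silyl]oxy}deca-2,6-dienoyl chloride | O=C(Cl)/C=C(\C)C[C@@H](C)/C=C(\C)C[C@H](O[Si](C(C)C)(C(C)C)C(C)C)COCc1ccccc1 | intermediate
12 | (5R,6E,9S)-10-(benzyloxy)-5,7-dimethyl-3-methylidene-9-{[tri(propan-2-yl)silyl]oxy}deca-1,6-dien-1-one (vinylketene) | O=C=CC(=C)C[C@@H](C)/C=C(\C)C[C@H](O[Si](C(C)C)(C(C)C)C(C)C)COCc1ccccc1 | intermediate
13 | 7-[(2S)-3-(benzyloxy)-2-{[tri(propan-2-yl)silyl]oxy}propyl]-4,7-dimethyl-2-methylidenebicyclo[3.1.1]heptan-6-one | O=C2[C@@H]3[C@H](C)CC(=C)[C@H]2[C@]3(C)C[C@H](O[Si](C(C)C)(C(C)C)C(C)C)COCc1ccccc1 | intermediate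
14 | diethyl (1-cyanoethyl)phosphonate | CCOP(=O)(OCC)C(C)C#N | starting material
15 | 2-[7-{(2S)-3-(benzyloxy)-2-{[tri(propan-2-yl)silyl]oxy}propyl}-4,7-dimethyl-2-methylidenebicyclo[3.1.1]heptan-6-ylidene]propanenitrile (alkene isomers) | N#CC(C)=C2[C@@H]3[C@H](C)CC(=C)[C@H]2[C@]3(C)C[C@H](O[Si](C(C)C)(C(C)C)C(C)C)COCc1ccccc1 | intermediate
16 | 2-[7-{(2S)-3-(benzyloxy)-2-{[tri(propan-2-yl)silyl]oxy}propyl}-4,7-dimethyl-2-methylidenebicyclo[3.1.1]heptan-6-yl]propanenitrile (C1 epimers) | N#CC(C)[C@H]2[C@@H]3[C@H](C)CC(=C)[C@H]2[C@]3(C)C[C@H](O[Si](C(C)C)(C(C)C)C(C)C)COCc1ccccc1 | intermediate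
17 | N-(diisobutylalumanyl)aldimine of 18 | CC(C)C[Al](CC(C)C)N=CC(C)[C@H]2[C@@H]3[C@H](C)CC(=C)[C@H]2[C@]3(C)C[C@H](O[Si](C(C)C)(C(C)C)C(C)C)COCc1ccccc1 | intermediate
18 | 2-[7-{(2S)-3-(benzyloxy)-2-{[tri(propan-2-yl)silyl]oxy}propyl}-4,7-dimethyl-2-methylidenebicyclo[3.1.1]heptan-6-yl]propanal (C1 epimers) | O=CC(C)[C@H]2[C@@H]3[C@H](C)CC(=C)[C@H]2[C@]3(C)C[C@H](O[Si](C(C)C)(C(C)C)C(C)C)COCc1ccccc1 | intermediate
19 | tert-butyl({2-[7-{(2S)-3-(benzyloxy)-2-{[tri(propan-2-yl)silyl]oxy}propyl}-4,7-dimethyl-2-methylidenebicyclo[3.1.1]heptan-6-yl]prop-1-en-1-yl}oxy)dimethylsilane (enol ether isomers) | CC(C)(C)[Si](C)(C)OC=C(C)[C@H]2[C@@H]3[C@H](C)CC(=C)[C@H]2[C@]3(C)C[C@H](O[Si](C(C)C)(C(C)C)C(C)C)COCc1ccccc1 | intermediate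
20 | (2S)-3-[6-{1-[(tert-butyldimethylsilyl)oxy]prop-1-en-2-yl}-4,7-dimethyl-2-methylidenebicyclo[3.1.1]heptan-7-yl]-2-{[tri(propan-2-yl)silyl]oxy}propan-1-ol | CC(C)(C)[Si](C)(C)OC=C(C)[C@H]2[C@@H]3[C@H](C)CC(=C)[C@H]2[C@]3(C)C[C@H](O[Si](C(C)C)(C(C)C)C(C)C)CO | intermediate
21 | (2S)-3-[6-{1-[(tert-butyldimethylsilyl)oxy]prop-1-en-2-yl}-4,7-dimethyl-2-methylidenebicyclo[3.1.1]heptan-7-yl]-2-{[tri(propan-2-yl)silyl]oxy}propanal | CC(C)(C)[Si](C)(C)OC=C(C)[C@H]2[C@@H]3[C@H](C)CC(=C)[C@H]2[C@]3(C)C[C@H](O[Si](C(C)C)(C(C)C)C(C)C)C=O | intermediate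
22 | 5-hydroxy-2,6,11-trimethyl-9-methylidene-4-{[tri(propan-2-yl)silyl]oxy}tricyclo[5.4.0.0²,⁸]undecane-6-carbaldehyde | O=C[C@]1(C)[C@H]2[C@@H]3[C@H](C)CC(=C)[C@H]2[C@]3(C)C[C@H](O[Si](C(C)C)(C(C)C)C(C)C)[C@H]1O | intermediate
23 | 6-(hydroxymethyl)-2,6,11-trimethyl-9-methylidene-4-{[tri(propan-2-yl)silyl]oxy}tricyclo[5.4.0.0²,⁸]undecan-5-ol | OC[C@]1(C)[C@H]2[C@@H]3[C@H](C)CC(=C)[C@H]2[C@]3(C)C[C@H](O[Si](C(C)C)(C(C)C)C(C)C)[C@H]1O | intermediate
24 | spiro-1,2,4-trioxolane (secondary ozonide) of 23 at C6 | OC[C@]1(C)[C@H]2[C@@H]3[C@H](C)CC4(OOCO4)[C@H]2[C@]3(C)C[C@H](O[Si](C(C)C)(C(C)C)C(C)C)[C@H]1O | intermediate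
25 | 5-hydroxy-6-(hydroxymethyl)-2,6,11-trimethyl-4-{[tri(propan-2-yl)silyl]oxy}tricyclo[5.4.0.0²,⁸]undecan-9-one | OC[C@]1(C)[C@H]2[C@@H]3[C@H](C)CC(=O)[C@H]2[C@]3(C)C[C@H](O[Si](C(C)C)(C(C)C)C(C)C)[C@H]1O | intermediate
26 | angelic acid, (2Z)-2-methylbut-2-enoic acid | C/C=C(/C)C(=O)O | starting material
27 | [5-hydroxy-2,6,11-trimethyl-9-oxo-4-{[tri(propan-2-yl)silyl]oxy}tricyclo[5.4.0.0²,⁸]undecan-6-yl]methyl (2Z)-2-methylbut-2-enoate | C/C=C(/C)C(=O)OC[C@]1(C)[C@H]2[C@@H]3[C@H](C)CC(=O)[C@H]2[C@]3(C)C[C@H](O[Si](C(C)C)(C(C)C)C(C)C)[C@H]1O | intermediate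
28 | (4,5-dihydroxy-2,6,11-trimethyl-9-oxotricyclo[5.4.0.0²,⁸]undecan-6-yl)methyl (2Z)-2-methylbut-2-enoate | C/C=C(/C)C(=O)OC[C@]1(C)[C@H]2[C@@H]3[C@H](C)CC(=O)[C@H]2[C@]3(C)C[C@H](O)[C@H]1O | intermediate
29 | {5-hydroxy-2,6,11-trimethyl-4-[(2Z)-2-methylbut-2-enoyloxy]-9-oxotricyclo[5.4.0.0²,⁸]undecan-6-yl}methyl (2Z)-2-methylbut-2-enoate | C/C=C(/C)C(=O)OC[C@]1(C)[C@H]2[C@@H]3[C@H](C)CC(=O)[C@H]2[C@]3(C)C[C@H](OC(=O)/C(C)=C\C)[C@H]1O | intermediate
30 | CNP0214984.1, {2,6,11-trimethyl-4,5-bis[(2Z)-2-methylbut-2-enoyloxy]-9-oxotricyclo[5.4.0.0²,⁸]undecan-6-yl}methyl (2Z)-2-methylbut-2-enoate | C/C=C(/C)C(=O)OC[C@]1(C)[C@H]2[C@@H]3[C@H](C)CC(=O)[C@H]2[C@]3(C)C[C@H](OC(=O)/C(C)=C\C)[C@H]1OC(=O)/C(C)=C\C | target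

**Step count and risks**

Total step count: 21. Longest linear sequence: 21 steps (from 1).

Steps most likely to fail:

Step 8 (key cycloaddition). The vinylketene may dimerise or oligomerise before it cyclises, base may deprotonate C5 instead of the methyl and lead to the endocyclic alkene isomer, or the relay from C4 may be incomplete. Fallback: setting out from acid chloride 11, dimethylamine gives N,N-dimethyl dienamide F1. Triflic anhydride and 2,4,6-collidine in refluxing 1,2-dichloroethane convert it into vinylketeniminium triflate F2, a more electrophilic ketene equivalent that does not dimerise. Its intramolecular [2+2] with the same polarity gives cyclobutaniminium triflate F3, and hydrolysis with aqueous NaHCO3 rejoins the route at cyclobutanone 13.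

Step 15 (seven-membered ring closure). Synclinal or chelated transition states may compete with the open one and erode the configuration at C11, and the aldol may revert on work-up. Fallback: setting out from 21, the ring is closed as in step 15 and the aldol mixture, 22 together with its C11 epimer F6, is oxidised without separation (Dess–Martin periodinane, NaHCO3, CH2Cl2) to the single β-keto aldehyde F7, in which C1 is quaternary and cannot enolise. Me4NBH(OAc)3 in MeCN–AcOH at −20 °C first reduces the aldehyde to β-hydroxy ketone F8 and then delivers hydride to the C11 ketone intramolecularly from the face of the CH2OH group (Evans–Saksena reduction), which places the C11 hydroxyl trans to CH2OH. The route is rejoined at diol 23.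

Step 10 (conjugate reduction). The transient α-cyano radical at C1 is a cyclobutylcarbinyl radical and may open the four-membered ring toward the allylic C7 before the second electron arrives, and protonation at C2 may not discriminate the two faces well. Fallback: setting out from alkylidene nitrile 15, i-Bu2AlH at −78 °C and hydrolysis give enal F4. Rhodium-catalysed 1,4-hydrosilylation (RhCl(PPh3)3, Et3SiH, benzene, 50 °C) delivers hydride to C2 in a two-electron step from the bridge face and gives triethylsilyl enol ether F5. K2CO3 in methanol releases the aldehyde, and the route is rejoined at 18.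

**Further compounds**

F1 | step 8 | (2E,5R,6E,9S)-10-(benzyloxy)-N,N,3,5,7-pentamethyl-9-{[tri(propan-2-yl)silyl]oxy}deca-2,6-dienamide | CN(C)C(=O)/C=C(\C)C[C@@H](C)/C=C(\C)C[C@H](O[Si](C(C)C)(C(C)C)C(C)C)COCc1ccccc1
F2 | step 8 | vinylketeniminium triflate derived from F1 | C[N+](C)=C=CC(=C)C[C@@H](C)/C=C(\C)C[C@H](O[Si](C(C)C)(C(C)C)C(C)C)COCc1ccccc1.[O-]S(=O)(=O)C(F)(F)F
F3 | step 8 | N,N-dimethyliminium triflate of cyclobutanone 13 | C[N+](C)=C2[C@@H]3[C@H](C)CC(=C)[C@H]2[C@]3(C)C[C@H](O[Si](C(C)C)(C(C)C)C(C)C)COCc1ccccc1.[O-]S(=O)(=O)C(F)(F)F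
F4 | step 10 | 2-[7-{(2S)-3-(benzyloxy)-2-{[tri(propan-2-yl)silyl]oxy}propyl}-4,7-dimethyl-2-methylidenebicyclo[3.1.1]heptan-6-ylidene]propanal | O=CC(C)=C2[C@@H]3[C@H](C)CC(=C)[C@H]2[C@]3(C)C[C@H](O[Si](C(C)C)(C(C)C)C(C)C)COCc1ccccc1
F5 | step 10 | triethylsilyl enol ether of aldehyde 18 | CC[Si](CC)(CC)OC=C(C)[C@H]2[C@@H]3[C@H](C)CC(=C)[C@H]2[C@]3(C)C[C@H](O[Si](C(C)C)(C(C)C)C(C)C)COCc1ccccc1
F6 | step 15 | C11 epimer of aldol 22 | O=C[C@]1(C)[C@H]2[C@@H]3[C@H](C)CC(=C)[C@H]2[C@]3(C)C[C@H](O[Si](C(C)C)(C(C)C)C(C)C)[C@@H]1O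
F7 | step 15 | 2,6,11-trimethyl-9-methylidene-5-oxo-4-{[tri(propan-2-yl)silyl]oxy}tricyclo[5.4.0.0²,⁸]undecane-6-carbaldehyde | O=C[C@]1(C)[C@H]2[C@@H]3[C@H](C)CC(=C)[C@H]2[C@]3(C)C[C@H](O[Si](C(C)C)(C(C)C)C(C)C)C1=O
F8 | step 15 | 6-(hydroxymethyl)-2,6,11-trimethyl-9-methylidene-4-{[tri(propan-2-yl)silyl]oxy}tricyclo[5.4.0.0²,⁸]undecan-5-one | OC[C@]1(C)[C@H]2[C@@H]3[C@H](C)CC(=C)[C@H]2[C@]3(C)C[C@H](O[Si](C(C)C)(C(C)C)C(C)C)C1=O
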